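**Plan**

- Retrosynthesis: both malonate C–O ester bonds are cut first, giving malonyl dichloride and two molecules of (13E)-labda-7,13-dien-15-ol. Then C12–C13 (alkylborane plus E enol triflate), C11–C12 and C9–C11 (two one-carbon olefinations), C3–C4 of ring A, and finally the C10–C1 and C10–CH3 bonds.
- Enabling feature: ring B (C5–C10), with its methyl on C8 of the C7=C8 alkene, an oxygen on C9 and a three-carbon branch on C5, is (R)-carvone atom for atom. The isopropenyl carbon is C4 with both geminal methyls latent, so a 2-chloroallyl group on C10 (C1–C2–C3) can close ring A onto the C4 cation.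
- Forward: carvone (ring B) → C10 made quaternary by methylation, then 2-chloroallylation → ring A closed by acid (C3–C4, C2 ketone) → C2 deoxygenated → C9=O converted into C9–C11 (diene, hydroboration to drimenol) and C11=C12 (Wittig) → side chain joined at C12–C13, ester reduced → two alcohol units joined through malonate.
- Stereochemistry: C5 comes from (R)-carvone. C10 comes from alkylation anti to the isopropenyl group, which also fixes the trans ring fusion. C9 comes from α-face hydroboration of the exocyclic 9(11)-alkene. 13E comes from stereoretentive coupling of an E enol triflate.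

Key step: step 3

Remark: positions are cited in labdane numbering (C1–C10 decalin, C11–C15 chain). The target is read as the malonate diester of two identical (5S,9S,10S,13E)-labda-7,13-dien-15-ol units, so one alcohol is made and used twice.

**Route**

Step 1
Reactants: 1 (R)-(−)-carvone; 2 iodomethane
Product: 4 (5R)-6-methylcarvone (C6 epimer mixture), via lithium dienolate 3 (not isolated)
Conditions: LDA, THF, −78 °C; then MeI, −78 → −20 °C
Reagents that add atoms: iodomethane, CI
Why: Kinetic α′-deprotonation of the enone gives the cross-conjugated lithium dienolate, which is C-methylated (enolate alkylation); the new C6 centre forms as an epimer mixture, which is immaterial because it is enolised again in step 2.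

Step 2
Reactants: 4 (5R)-6-methylcarvone; 5 2,3-dichloropropene
Product: 7 (5S,6S)-6-(2-chloroallyl)-6-methylcarvone, via lithium enolate 6 (not isolated)
Conditions: LDA, THF, −78 → −10 °C; then DMPU, 2,3-dichloropropene, NaI (cat.), −78 °C → rt
Reagents that add atoms: 2,3-dichloropropene, C=C(Cl)CCl
Why: Second enolate alkylation, with the allylic chloride activated in situ by iodide; the electrophile should add to the enolate face opposite the neighbouring C5 isopropenyl group, so the chloroallyl arm ends trans to isopropenyl and the methyl cis, which sets the quaternary centre that becomes C10.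

Step 3
Reactants: 7 (5S,6S)-6-(2-chloroallyl)-6-methylcarvone
Product: 8 (5S,10S)-4,4,8,10-tetramethyl-trans-octal-7-ene-2,9-dione (labdane numbering)
Conditions: 90% aq. H2SO4, 0 °C → rt; then ice–water
Reagents that add atoms: water, O
Why: Sulfuric acid protonates the isopropenyl CH2, the most basic alkene present because the enone is O-protonated and the vinyl chloride is deactivated by chlorine, to give the tertiary C4 cation that already carries both methyl groups; the CH2 terminus of the 2-chloroallyl group on C10 attacks it to form C3–C4, and the chlorine-stabilised C2 cation is hydrated in the medium and loses HCl to leave the ketone. The closest known reaction type is the Lansbury chloro-olefin annulation, a cation–olefin cyclisation terminated by a vinyl chloride acting as a masked ketone. Ring A closes in the 6-endo-trig mode through a chair-like transition state, attack occurring at the CH2 terminus because only that regiochemistry gives a heteroatom-stabilised cation. No stereocentre is created: C5 comes from carvone and C10 from step 2, and because the two reacting arms are trans (diequatorial) on ring B only the trans-fused decalin can form. The step needs chemoselective protonation and ring closure faster than a 1,2-hydride shift from C5 or proton loss; the protonated enone is inert as a nucleophile, the tether holds the polarised vinyl chloride within reach of the cation, and reversible proton loss to the isopropylidene isomer only returns the same cation.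

Step 4
Reactants: 8 (5S,10S)-4,4,8,10-tetramethyl-trans-octal-7-ene-2,9-dione
Product: 9 C2 mono-tosylhydrazone of 8
Conditions: TsNHNH2 (1.05 equiv), EtOH, cat. AcOH, 50 °C
Reagents that add atoms: 4-methylbenzenesulfonohydrazide, Cc1ccc(cc1)S(=O)(=O)NN
Why: Tosylhydrazone condensation should occur only at the saturated ring-A ketone, because the C9 carbonyl is conjugated and flanked by the quaternary C10 and the methyl-bearing C8; no stereocentre is touched.

Step 5
Reactants: 9 C2 mono-tosylhydrazone of 8
Product: 11 (5S,10S)-4,4,8,10-tetramethyl-trans-octal-7-en-9-one, via N-boryl tosylhydrazine 10 (not isolated)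
Conditions: catecholborane (1.2 equiv), CHCl3, 0 °C → rt; then NaOAc·3H2O, reflux
Reagents that add atoms: none
Why: Kabalka-type tosylhydrazone reduction, in which catecholborane hydroborates the C=N bond and acetate-induced loss of sulfinate gives a diazene that extrudes N2 to leave CH2 at C2; the hindered conjugated C9 ketone should react far more slowly with the borane than the hydrazone.

Step 6
Reactants: 11 (5S,10S)-4,4,8,10-tetramethyl-trans-octal-7-en-9-one
Product: 13 drima-7,9(11)-diene, via β-hydroxysilane 12 (not isolated)
Conditions: Me3SiCH2Li, THF–pentane, −78 → 0 °C; H2O quench; then KH, THF, rt on the crude carbinol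
Reagents that add atoms: (trimethylsilyl)methyllithium, [Li]C[Si](C)(C)C
Why: Peterson olefination, in which the small silylmethyllithium adds 1,2 to the hindered enone (no α′-hydrogen; expected from the α face, a centre that is destroyed again) and the potassium alkoxide undergoes syn-elimination of silanolate to give the exocyclic methylene under base, avoiding acid that could isomerise the diene.

Step 7
Reactants: 13 drima-7,9(11)-diene
Product: 15 drimenol, via C11 alkyl-9-BBN 14 (not isolated)
Conditions: 9-BBN, THF, rt → 50 °C; then 3 M NaOH, 30% H2O2, 0 °C → rt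
Reagents that add atoms: hydrogen peroxide, OO
Why: Hydroboration–oxidation, in which 9-BBN adds anti-Markovnikov only to the 1,1-disubstituted exocyclic alkene (the trisubstituted ring alkene is inert to it), placing boron on C11 and hydrogen on C9 syn from the α face opposite the axial C10 methyl on the adjacent carbon, which should set 9α-H and a β C11 (9S); oxidation proceeds with retention.

Step 8
Reactants: 15 drimenol
Product: 16 drimenal
Conditions: Dess–Martin periodinane, NaHCO3, CH2Cl2, 0 °C → rt
Reagents that add atoms: none
Why: Dess–Martin oxidation under bicarbonate buffering gives the β,γ-unsaturated aldehyde without the acid or base that would epimerise C9 or move the alkene into conjugation.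

Step 9
Reactants: 16 drimenal
Product: 17 (5S,9S,10S)-9-vinyl compound (13,14,15,16-tetranorlabda-7,11-diene)
Conditions: Ph3PCH3Br, KHMDS, THF, 0 °C; then 16, −78 → 0 °C
Reagents that add atoms: methyltriphenylphosphonium bromide (as its ylide), C[P+](c1ccccc1)(c1ccccc1)c1ccccc1.[Br-]
Why: Wittig methylenation with the non-stabilised ylide is fast on the aldehyde at low temperature, while the C9–H next to the quaternary C10 is too hindered to be removed, so the C9 configuration should be kept.

Step 10
Reactants: 18 ethyl acetoacetate
Product: 19 ethyl (2E)-3-(trifluoromethylsulfonyloxy)but-2-enoate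
Conditions: Tf2O, aq. Me4NOH, toluene, 5 °C (biphasic)
Reagents that add atoms: trifluoromethanesulfonic anhydride, O=S(=O)(OS(=O)(=O)C(F)(F)F)C(F)(F)F
Why: O-Triflation of the β-keto ester enolate, which with the non-coordinating tetramethylammonium counter-ion reacts in its open, non-chelated form and should give the E enol triflate (OTf trans to the ester), a known counter-ion-controlled enol triflate synthesis.

Step 11
Reactants: 17 (5S,9S,10S)-9-vinyl compound; 19 ethyl (2E)-3-(trifluoromethylsulfonyloxy)but-2-enoate
Product: 21 ethyl (13E)-labda-7,13-dien-15-oate, via C12 alkyl-9-BBN 20 (not isolated)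
Conditions: 9-BBN, THF, rt; then 19, PdCl2(dppf)·CH2Cl2 (cat.), K3PO4·H2O, THF–DMF, rt → 50 °C
Reagents that add atoms: ethyl (2E)-3-(trifluoromethylsulfonyloxy)but-2-enoate (19), CCOC(=O)/C=C(\C)OS(=O)(=O)C(F)(F)F
Why: B-alkyl Suzuki–Miyaura coupling, in which 9-BBN hydroborates only the monosubstituted vinyl group at its terminus and the unhindered primary alkylborane couples with the activated enol triflate with retention of alkene geometry, so 13E is inherited from 19 and no decalin stereocentre is involved.

Step 12
Reactants: 21 ethyl (13E)-labda-7,13-dien-15-oate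
Product: 22 (13E)-labda-7,13-dien-15-ol
Conditions: DIBAL-H (2.2 equiv), CH2Cl2, −78 °C; Rochelle salt work-up
Reagents that add atoms: none
Why: DIBAL-H 1,2-reduction of the α,β-unsaturated ester gives the allylic alcohol without touching either trisubstituted alkene or the E geometry.

Step 13
Reactants: 22 (13E)-labda-7,13-dien-15-ol (2 equiv); 23 malonyl dichloride
Product: 24 bis[(13E)-labda-7,13-dien-15-yl] malonate (target)
Conditions: malonyl dichloride (0.5 equiv), pyridine, CH2Cl2, −20 → 0 °C
Reagents that add atoms: malonyl dichloride, O=C(Cl)CC(=O)Cl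
Why: Twofold acylation (esterification) of the primary allylic alcohol by the diacid chloride, with pyridine scavenging HCl so that the allylic system and the ring alkene are not attacked by acid; two identical units give the symmetrical diester.

**Compound list**

1 | (R)-(−)-carvone, (5R)-2-methyl-5-(prop-1-en-2-yl)cyclohex-2-en-1-one | CC1=CC[C@@H](C(C)=C)CC1=O | starting material
2 | iodomethane | CI | starting material
3 | lithium cross-conjugated dienolate of 1 (O–Li on C1, C1=C6; C5 unchanged) | CC1=CC[C@@H](C(C)=C)C=C1O[Li] | intermediate (not isolated)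
4 | (5R,6RS)-2,6-dimethyl-5-(prop-1-en-2-yl)cyclohex-2-en-1-one (6-methylcarvone, C6 epimers) | CC1=CC[C@@H](C(C)=C)C(C)C1=O | intermediate
5 | 2,3-dichloroprop-1-ene | C=C(Cl)CCl | starting material
6 | lithium enolate of 4 (O–Li on C1, C1=C6 tetrasubstituted) | CC1=CC[C@@H](C(C)=C)C(C)=C1O[Li] | intermediate (not isolated)
7 | (5S,6S)-6-(2-chloroprop-2-en-1-yl)-2,6-dimethyl-5-(prop-1-en-2-yl)cyclohex-2-en-1-one (chloroallyl trans to isopropenyl) | CC1=CC[C@@H](C(C)=C)[C@](C)(CC(Cl)=C)C1=O | intermediate (key-step precursor)
8 | (4aS,8aS)-2,5,5,8a-tetramethyl-4a,5,6,8-tetrahydronaphthalene-1,7(4H,8aH)-dione; labdane numbering (5S,10S)-7-ene-2,9-dione, trans-fused | CC1=CC[C@H]2C(C)(C)CC(=O)C[C@]2(C)C1=O | intermediate (key-step product)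
9 | mono-(4-methylbenzenesulfonyl)hydrazone of 8 at the ring-A (C2) ketone, C=N geometry undefined | CC1=CC[C@H]2C(C)(C)CC(=NNS(=O)(=O)c3ccc(C)cc3)C[C@]2(C)C1=O | intermediate
10 | C2 N-(1,3,2-benzodioxaborol-2-yl)-N′-tosylhydrazine (nitrogen β expected; centre lost on fragmentation) | CC1=CC[C@H]2C(C)(C)C[C@@H](N(NS(=O)(=O)c3ccc(C)cc3)B3Oc4ccccc4O3)C[C@]2(C)C1=O | intermediate (not isolated)
11 | (4aS,8aS)-2,5,5,8a-tetramethyl-4a,5,6,7,8,8a-hexahydronaphthalen-1(4H)-one | CC1=CC[C@H]2C(C)(C)CCC[C@]2(C)C1=O | intermediate
12 | (1S,4aS,8aS)-2,5,5,8a-tetramethyl-1-[(trimethylsilyl)methyl]-1,4,4a,5,6,7,8,8a-octahydronaphthalen-1-ol (CH2SiMe3 α, OH β) | CC1=CC[C@H]2C(C)(C)CCC[C@]2(C)[C@@]1(C[Si](C)(C)C)O | intermediate (not isolated)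
13 | drima-7,9(11)-diene, (4aS,8aS)-2,5,5,8a-tetramethyl-1-methylidene-1,4,4a,5,6,7,8,8a-octahydronaphthalene | CC1=CC[C@H]2C(C)(C)CCC[C@]2(C)C1=C | intermediate
14 | 9-(drim-7-en-11-yl)-9-borabicyclo[3.3.1]nonane (9S) | CC1=CC[C@H]2C(C)(C)CCC[C@]2(C)[C@H]1CB1C2CCCC1CCC2 | intermediate (not isolated)
15 | drimenol, [(1S,4aS,8aS)-2,5,5,8a-tetramethyl-1,4,4a,5,6,7,8,8a-octahydronaphthalen-1-yl]methanol | CC1=CC[C@H]2C(C)(C)CCC[C@]2(C)[C@H]1CO | intermediate
16 | drimenal, (1S,4aS,8aS)-2,5,5,8a-tetramethyl-1,4,4a,5,6,7,8,8a-octahydronaphthalene-1-carbaldehyde | CC1=CC[C@H]2C(C)(C)CCC[C@]2(C)[C@H]1C=O | intermediate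
17 | (1S,4aS,8aS)-1-ethenyl-2,5,5,8a-tetramethyl-1,4,4a,5,6,7,8,8a-octahydronaphthalene | CC1=CC[C@H]2C(C)(C)CCC[C@]2(C)[C@H]1C=C | intermediate
18 | ethyl acetoacetate | CCOC(=O)CC(C)=O | starting material
19 | ethyl (2E)-3-{[(trifluoromethyl)sulfonyl]oxy}but-2-enoate | CCOC(=O)/C=C(\C)OS(=O)(=O)C(F)(F)F | intermediate
20 | 9-{2-[(1S,4aS,8aS)-2,5,5,8a-tetramethyl-1,4,4a,5,6,7,8,8a-octahydronaphthalen-1-yl]ethyl}-9-borabicyclo[3.3.1]nonane | CC1=CC[C@H]2C(C)(C)CCC[C@]2(C)[C@H]1CCB1C2CCCC1CCC2 | intermediate (not isolated)
21 | ethyl (13E)-labda-7,13-dien-15-oate, ethyl (2E)-3-methyl-5-[(1S,4aS,8aS)-2,5,5,8a-tetramethyl-1,4,4a,5,6,7,8,8a-octahydronaphthalen-1-yl]pent-2-enoate | CC1=CC[C@H]2C(C)(C)CCC[C@]2(C)[C@H]1CC/C(C)=C/C(=O)OCC | intermediate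
22 | (13E)-labda-7,13-dien-15-ol (5S,9S,10S) | CC1=CC[C@H]2C(C)(C)CCC[C@]2(C)[C@H]1CC/C(C)=C/CO | intermediate
23 | malonyl dichloride | O=C(Cl)CC(=O)Cl | starting material
24 | bis[(13E)-labda-7,13-dien-15-yl] propanedioate (CNP0113044.1) | CC1=CC[C@H]2C(C)(C)CCC[C@]2(C)[C@H]1CC/C(C)=C/COC(=O)CC(=O)OC/C=C(\C)CC[C@H]1C(C)=CC[C@H]2C(C)(C)CCC[C@]12C | target

**Step count and risks**

Total step count: 13. Longest linear sequence: 12 (steps 1–9 and 11–13; step 10 prepares the coupling partner).

Steps most likely to fail:

1. Step 3. Ring closure may lose out to other fates of the C4 cation (1,2-hydride shift from C5, proton loss, capture by the medium) or to premature hydrolysis of the vinyl chloride to an acetonyl group before the cation is formed. The fallback sets out from 7 and returns at 8, separating cation generation from hydrolysis under aprotic conditions. Dry HCl in CH2Cl2 at −20 °C should add in the Markovnikov sense to the isopropenyl group and give the tertiary chloride (5R,6S)-6-(2-chloroprop-2-en-1-yl)-5-(2-chloropropan-2-yl)-2,6-dimethylcyclohex-2-en-1-one F1. Ionisation of F1 with SnCl4 in CH2Cl2 at −78 °C generates the same C4 cation without protonating the medium; after ring closure the C2 cation collects chloride to give the geminal dichloride (4aS,8aS)-7,7-dichloro-2,5,5,8a-tetramethyl-4a,5,6,7,8,8a-hexahydronaphthalen-1(4H)-one F2. Brief treatment of F2 with cold 90% sulfuric acid followed by water should hydrolyse it to 8.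

2. Step 7. Hydroboration of the hindered, conjugated exocyclic alkene may be slow, which would allow erosion of facial selectivity at C9 or competing attack on the ring alkene. The fallback sets out from 11 and returns at 15, with C9 set by inversion at palladium instead of by reagent approach. Corey–Chaykovsky reaction of 11 with dimethylsulfonium methylide (Me3S+ I−, n-BuLi, THF, −10 °C) should add CH2 to the C9 carbonyl from the α face and give the vinyl oxirane (9S)-9,11-epoxydrim-7-ene F3 with the oxygen β. Palladium-catalysed hydrogenolysis of this alkenyl oxirane with formic acid and triethylamine (Pd2(dba)3·CHCl3, n-Bu3P, dioxane, rt; Tsuji–Shimizu conditions) opens C9–O with palladium on the α face. Hydride is then delivered from palladium to the more substituted allyl terminus C9, leaving 9α-H, the β CH2OH group and the 7-ene, which is 15.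

3. Step 11. The enol triflate may be lost by base-induced elimination or hydrolysis, its geometry may erode, or transmetalation may be slow enough for protodeboronation to compete. The fallback sets out from 17 and returns at 21, replacing cross-coupling by a stereospecific syn-carbocupration. Borane 20, made from 17 as in step 11, is cleaved with I2 and NaOMe in THF–MeOH to give (1S,4aS,8aS)-1-(2-iodoethyl)-2,5,5,8a-tetramethyl-1,4,4a,5,6,7,8,8a-octahydronaphthalene F4. Iodine–lithium exchange with t-BuLi (2 equiv, Et2O–pentane, −78 °C) gives the primary alkyllithium F5, and CuI (0.5 equiv) converts it into the lithium dialkylcuprate F6. Addition of F6 to ethyl but-2-ynoate (CC#CC(=O)OCC) in THF at −78 °C, with protonation at that temperature, places the alkyl group and the new hydrogen cis, so the chain is trans to the ester and the product is 21.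

**Further compounds**

F1 | step 3 | (5R,6S)-6-(2-chloroprop-2-en-1-yl)-5-(2-chloropropan-2-yl)-2,6-dimethylcyclohex-2-en-1-one | CC1=CC[C@@H](C(C)(C)Cl)[C@](C)(CC(Cl)=C)C1=O
F2 | step 3 | (4aS,8aS)-7,7-dichloro-2,5,5,8a-tetramethyl-4a,5,6,7,8,8a-hexahydronaphthalen-1(4H)-one | CC1=CC[C@H]2C(C)(C)CC(Cl)(Cl)C[C@]2(C)C1=O
F3 | step 7 | (9S)-9,11-epoxydrim-7-ene (spiro-oxirane on C9, oxygen β) | CC1=CC[C@H]2C(C)(C)CCC[C@]2(C)[C@]13CO3
F4 | step 11 | (1S,4aS,8aS)-1-(2-iodoethyl)-2,5,5,8a-tetramethyl-1,4,4a,5,6,7,8,8a-octahydronaphthalene | ICC[C@H]1C(C)=CC[C@H]2C(C)(C)CCC[C@]12C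
F5 | step 11 | {2-[(1S,4aS,8aS)-2,5,5,8a-tetramethyl-1,4,4a,5,6,7,8,8a-octahydronaphthalen-1-yl]ethyl}lithium | [Li]CC[C@H]1C(C)=CC[C@H]2C(C)(C)CCC[C@]12C
F6 | step 11 | lithium bis{2-[(1S,4aS,8aS)-2,5,5,8a-tetramethyl-1,4,4a,5,6,7,8,8a-octahydronaphthalen-1-yl]ethyl}cuprate | [Li+].CC1=CC[C@H]2C(C)(C)CCC[C@]2(C)[C@H]1CC[Cu-]CC[C@H]1C(C)=CC[C@H]2C(C)(C)CCC[C@]12C
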